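Follow the coupling partner.

| flask | substrate | coupling partner | remark | time |
|---|---|---|---|---|
| amber | 0.50 mM | 0.95 mM | run made earlier |  |
| grey | 2 mM | 0.95 mM | run made earlier |  |
| red | 1 mM | 1.9 mM | run made earlier |  |
| flask | 1.0 mM | 0.950 mM |  | 25 min |

- amber (time / min: substrate / %, single product / %, other mono adduct / %): 4.00: 0, 39.9, 10.0; 8.00: 0.2, 39.3, 10.1; 12.0: 0.1, 40.0, 10.0; 15.0: 0, 39.9, 10.2; 20.0: 0.5, 39.7, 9.9; 25.0: 0, 39.6, 10.5
- grey (time / min: substrate / %, single product / %, other mono adduct / %): 1.50: 34.9, 0.7, 15.4; 5.00: 34.5, 0.2, 15.7; 8.00: 34.9, 0.8, 14.9; 15.0: 34.2, 0.2, 15.3; 20.0: 34.3, 0, 15.5; 25.0: 34.6, 0.6, 14.9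
- red (time / min: substrate / %, single product / %, other mono adduct / %): 5.00: 0, 37.2, 4.8; 10.0: 0.1, 37.4, 4.4; 15.0: 0, 37.4, 3.9; 20.0: 0, 37.5, 4.4; 25.0: 0, 37.4, 5.0

(standard deviation of a reading: 0.3 percentage points)

- the earlier runs were read with a standard deviation of 0.3 percentage points
- a reading or a percentage of single product counts all its forms, free or not

* the substrate standing at 25 min, as a percentage of the substrate charged
* the single product standing at 25 min, as a percentage of the substrate charged
* the other mono adduct standing at 25 min, as a percentage of the substrate charged
* the bis adduct standing at 25 min, as a percentage of the substrate charged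

The earlier runs are flat from their first readings, so each shows an end state. I audit grey, where substrate still stands at 34.6% at 25.0 min, so I take the partner as the limiting reagent there. By that reading grey has lost 1.31 mM of substrate on 0.95 mM of partner. Substrate lost per partner charged, with substrate left over, I call the take: 1.38.

Now the entries. The two mono adducts, each one substrate on one partner, hold 0.310 mM. That leaves 0.640 mM of partner to account for 0.998 mM of substrate, more substrate than partner. The bis adduct, one substrate on two partners, pulls the wrong way, so I suppose an unread product that holds two substrates on one partner. Assuming no other sink, both columns close with 0.452 mM in that product and 0.0940 mM in bis adduct.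

For the flask, my reckoning is this: if the take read in grey holds at this lower substrate charge, its 0.950 mM of partner could carry 1.31 mM of substrate, above the 1.0 mM charged, so I expect no substrate standing. The forecast says substrate 2%, single product 8%, other mono adduct 18% and bis adduct 72%, with “bis adduct is the remainder”, whereas my ledger sends a part of that remainder to the two-substrate product.

The flask gives substrate 0%, single product 10.1%, other mono adduct 20.2% and bis adduct 13.6%.

    substrate + coupling partner → single product (k = 789 M⁻¹ s⁻¹)
    substrate + coupling partner → other mono adduct (k = 606 M⁻¹ s⁻¹)
    coupling partner + single product → bis adduct (k = 119 M⁻¹ s⁻¹)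
    coupling partner + other mono adduct → bis adduct (k = 808 M⁻¹ s⁻¹)
    coupling partner → decomposed reagent (k = 0.101 s⁻¹)
    substrate + single product → side product (k = 55.4 M⁻¹ s⁻¹)
    crystals ⇌ single product, rate k7*(cs7 - [single product]) while solid is left; crystals form when [single product] > cs7 (solubility = 0.490 mM, k = 38.9 s⁻¹)

The two-substrate product is the side product, which stands in the flask at 56.0% of the substrate charged, each one counted as two, and the flask has 0% of its partner left. Single product stands low in this flask in part through two steps acting together, its loss with substrate to side product and the branch to other mono adduct: from 10.1%, it rises to 38.3% without the first and 34.5% without the second. With 1.7 mM of substrate, the take leaves 23.1% of the substrate charged, and that neighbour flask holds substrate at 25.2%.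

All runs were computed from invented constants; the scatter is artificial.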